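The closed, stirred larch flask holds substrate and enzyme at constant temperature, and the readings follow target as a percentage of the substrate charged. The same flask is asked about at later times.

- larch: substrate 0.10 M; enzyme 10 µM; the very flask that is asked about, followed so far
- flask: substrate 0.10 M; enzyme 10 µM; time 4.0 h

- larch (time / min: target / %): 10.0: 40; 20.0: 53; 30.0: 58; 60.0: 69; 120: 70

(readings scatter by 1.5 percentage points)

- steps under discussion: substrate + enzyme -> target + enzyme; target <-> isomer of the product

- amount of target in percent of the substrate charged, at 25 min, 80 min and 4.0 h

I draw the larch curve from its start. The first reading gives a slope of 0.0400 min⁻¹ as a fraction of the charge. Between 20.0 min and 30.0 min the gain has shrunk to 5 percentage points. The last stretch gains 1 point in 60.0 min, which is less than the scatter of one reading, so I freeze target there. The mean of the readings at 60.0 min and 120 min is 69.5%, good to 1.1 points, and I call it the frozen level.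

The starting slope, carried straight on, meets that level at 17.4 min, the knee of the curve. The time 25 min is later than the knee and stands midway between two readings, so I take their mean, 55.5%. The time 80 min lies inside the flat stretch and 4.0 h beyond it, so for both I carry the frozen level, the second by extrapolation.

The forecast gives 56%, 70% and 69%, each apart from my figure by less than the scatter of one reading. Of the plateau it says: “These readings cannot separate the two.”

The flask gives 55.7%, 69.3% and 70.1%.

    substrate + enzyme → target + enzyme, rate k1*[substrate]^3*[enzyme]/(1 + ([substrate]/Kh1)^3) (0.120 M, k = 17000 L³ mol⁻³ s⁻¹)
    target ⇌ isomer of the product (K = 0.350, k = 2.60 × 10⁻⁵ s⁻¹)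

At 4.00 h the flask stands at 70.1%, beside the frozen level of 69.5%, yet it still holds substrate at 14.3% and enzyme at 100%, while isomer of the product has reached 15.6%. A second flask, the same charge without the turning of target into isomer of the product, stands at 85.7% at that hour, which is 16 points above the frozen level. So that turning is what holds target down in this flask, by 16 points.

All runs come from a simulation on assumed constants; scatter was added.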